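**Numbering and target check.** Lignan numbering is used: ring O–C7'(Ar)–C8'(C9'H2OH)–C8[C7H(OH)Ar]–C9H2. The SMILES corresponds to a (2S,3R,4R)-oxolane (7'S, 8'R, 8R; 2,3-trans and 3,4-cis) with a 7R carbinol.

**Assumption.** The TIPS-protected aryl building blocks are made rather than bought. Ar = 3-methoxy-4-(triisopropylsilyloxy)phenyl throughout.

## Retrosynthetic overview
1. 12 ⇐ 11 ⇐ 10. The C7–OH and C9'H2OH groups are released together by reducing a cis-fused furofuranone, so the lactone ring is sacrificial.
2. 10 ⇐ 9 + CO (key step). One Pd(II) oxidative carbonylative double cyclisation of an acyclic ene-1,3-diol forms the oxolane (O–C7') first, then C8'–C9' from CO, then the γ-lactone. This sets C7' and C8'.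
3. 9 ⇐ 6 + 8 by cross-metathesis, which brings in the C7' aryl group as an (E)-styrene.
4. 6 ⇐ 2 + 5 by catalytic enantioselective syn-(borylmethyl)allylation and oxidation, which sets C7 and C8. 5 ⇐ butadiene + B2pin2.
5. Avoided on purpose: butyrolactone aldol or conjugate-addition assembly followed by benzylic-cation cycloetherification of a polyol.

## Route

**Step 1**
- Reactants: 1, vanillin
- Product: 2, 3-methoxy-4-(triisopropylsilyloxy)benzaldehyde
- Conditions: TIPSCl, imidazole, DMF, rt
- Reagents that add atoms: triisopropylsilyl chloride, CC(C)[Si](Cl)(C(C)C)C(C)C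
- Why: Imidazole-promoted phenol silylation (silyl ether protection); the aryl OTIPS group survives perborate, AcOH/CuCl2 and LiAlH4 and is removed by fluoride, so neither acid nor hydrogenolysis touches the labile benzylic C–O bonds at the end.

**Step 2**
- Reactants: 3, buta-1,3-diene; 4, bis(pinacolato)diboron
- Product: 5, (Z)-1,4-bis(4,4,5,5-tetramethyl-1,3,2-dioxaborolan-2-yl)but-2-ene
- Conditions: Pt(PPh3)4 (3 mol %), PhMe, 80 °C, sealed tube
- Reagents that add atoms: none beyond 3 and 4
- Why: Miyaura Pt(0)-catalysed 1,4-diboration of a 1,3-diene, in which insertion of the s-cis diene into the Pt–B bond and reductive elimination deliver the Z-alkene selectively.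

**Step 3**
- Reactants: 2; 5
- Product: 6, (1R,2R)-2-ethenyl-1-Ar-propane-1,3-diol
- Conditions: (R)-TRIP phosphoric acid (5 mol %), 4 Å MS, PhMe, −30 °C; then NaBO3·4H2O, THF/H2O, rt
- Reagents that add atoms: sodium perborate (O source), [Na+].[Na+].O[B-]1(O)OO[B-](O)(O)OO1
- Why: Chiral-phosphoric-acid-catalysed allylboration through a closed Zimmerman–Traxler chair, where the Z γ-CH2Bpin group gives the syn relationship (C8 relative to C7) and (R)-TRIP directs Re-face attack (7R); the remaining primary, non-allylic C–B bond is then oxidised to C9–OH, as in known tandem diene diboration/allylboration/oxidation and CPA (Z)-crotylboration.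

**Step 4**
- Reactants: 7, 2-methoxy-4-vinylphenol
- Product: 8, triisopropyl(2-methoxy-4-vinylphenoxy)silane
- Conditions: TIPSCl, imidazole, DMF, rt
- Reagents that add atoms: triisopropylsilyl chloride, CC(C)[Si](Cl)(C(C)C)C(C)C
- Why: The same phenol silylation as Step 1; the styrene is inert and no stereocentre is involved.

**Step 5**
- Reactants: 6; 8 (3 equiv)
- Product: 9, (1R,2R)-1-Ar-2-[(E)-2-Ar-ethenyl]propane-1,3-diol
- Conditions: Hoveyda–Grubbs II (5 mol %), CH2Cl2, 40 °C (−C2H4)
- Reagents that add atoms: none beyond 8
- Why: Olefin cross-metathesis between a fast-reacting styrene and a slower allylically branched terminal alkene is selective for the cross product and for the E-alkene; free alcohols and silyl ethers are tolerated and C7/C8 are not touched.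

**Step 6 (key step)**
- Reactants: 9
- Product: 10, (3R,3aR,6S,6aS)-3,6-bis(Ar)tetrahydro-1H,3H-furo[3,4-c]furan-1-one (cis-fused; C3 aryl endo, C6 aryl exo)
- Conditions: PdCl2(MeCN)2 (10 mol %), CuCl2 (3 equiv), NaOAc (3 equiv), AcOH, CO (1 atm), rt
- Reagents that add atoms: carbon monoxide, [C-]#[O+]
- Why: Proposed new method: a Semmelhack/Tamaru-type oxycarbonylative bis-cyclisation of an ene-diol run in 5-endo mode, in which Pd(II) is held by C7–OH coordination on the alkene face syn to the C7 arm, the primary C9–OH adds anti (chloride-rich medium) at the benzylic carbon of the electron-rich (E)-styrene (the same geometry as 5-endo-trig iodoetherification of (E)-homoallylic alcohols) to give the 2,3-trans σ-alkyl-Pd, CO inserts with retention, and only the acyl-Pd cis to C7–OH can lactonise while oxypalladation is reversible, so C7' (S) and C8' are set from C8; the closest known reactions are anti-alkoxypalladation/carbonylation of styrenes and Pd(II)/CuCl2 conversion of 4-ene-1,3-diols into cis-bicyclic lactones.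

**Step 7**
- Reactants: 10
- Product: 11, (R)-[(3R,4R,5S)-4-(hydroxymethyl)-5-Ar-oxolan-3-yl](Ar)methanol (bis-O-TIPS target)
- Conditions: LiAlH4, THF, 0 °C; Rochelle salt work-up
- Reagents that add atoms: none
- Why: Hydride reduction of the lactone cleaves only the acyl C–O bond, so C7 keeps its R configuration and C9' becomes CH2OH; the benzylic ether and the aryl OTIPS groups are inert.

**Step 8**
- Reactants: 11
- Product: 12, target
- Conditions: TBAF/AcOH (1:1, 2.2 equiv), THF, 0 °C; pH 7 buffer work-up
- Reagents that add atoms: none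
- Why: Buffered fluoride desilylation of the aryl silyl ethers at 0 °C avoids both acid (which would cyclise the product to a furofuran) and strongly basic phenoxide conditions (quinone methide formation), so all four stereocentres are retained.

## Compound list
| No. | Name | SMILES | Role |
|---|---|---|---|
| 1 | vanillin | O=Cc1ccc(O)c(OC)c1 | starting material |
| 2 | 3-methoxy-4-(TIPSO)benzaldehyde | O=Cc1ccc(O[Si](C(C)C)(C(C)C)C(C)C)c(OC)c1 | intermediate |
| 3 | buta-1,3-diene | C=CC=C | starting material |
| 4 | bis(pinacolato)diboron | CC1(C)OB(OC1(C)C)B1OC(C)(C)C(C)(C)O1 | starting material |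
| 5 | (Z)-1,4-bis(Bpin)but-2-ene | CC1(C)OB(C/C=C\CB2OC(C)(C)C(C)(C)O2)OC1(C)C | intermediate |
| 6 | (1R,2R)-vinyl diol | OC[C@H]([C@@H](O)c1ccc(O[Si](C(C)C)(C(C)C)C(C)C)c(OC)c1)C=C | intermediate |
| 7 | 2-methoxy-4-vinylphenol | C=Cc1ccc(O)c(OC)c1 | starting material |
| 8 | TIPS ether of 7 | C=Cc1ccc(O[Si](C(C)C)(C(C)C)C(C)C)c(OC)c1 | intermediate |
| 9 | (1R,2R,E)-ene-diol | OC[C@H]([C@@H](O)c1ccc(O[Si](C(C)C)(C(C)C)C(C)C)c(OC)c1)/C=C/c1ccc(O[Si](C(C)C)(C(C)C)C(C)C)c(OC)c1 | intermediate |
| 10 | (3R,3aR,6S,6aS)-furofuranone | COc1cc([C@H]2OC[C@@H]3[C@H](c4ccc(O[Si](C(C)C)(C(C)C)C(C)C)c(OC)c4)OC(=O)[C@H]23)ccc1O[Si](C(C)C)(C(C)C)C(C)C | intermediate |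
| 11 | bis-O-TIPS derivative of the target | COc1cc([C@H]2OC[C@H]([C@@H](O)c3ccc(O[Si](C(C)C)(C(C)C)C(C)C)c(OC)c3)[C@@H]2CO)ccc1O[Si](C(C)C)(C(C)C)C(C)C | intermediate |
| 12 | target | COc1cc([C@H]2OC[C@H]([C@@H](O)c3ccc(O)c(OC)c3)[C@@H]2CO)ccc1O | target |

## Step count
- Total steps: 8.
- Longest linear sequence: 6 (1 → 2 → 6 → 9 → 10 → 11 → 12).

## Three steps most likely to fail

1. **Step 6.**
   - Risks: the 5-endo oxypalladation may be too slow. The C7–OH may attack instead and give the 2,5-diaryl isomer. Pd may sit anti to the C7 arm, which leads to a trans acid with the wrong C7'. β-Hydride elimination may give a dihydrofuran.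
   - Fallback: switch to a radical ring construction that needs no CO.
     - Make the 3-aryl-propargyl ether of enantioenriched 1-Ar-prop-2-en-1-ol and epoxidise the vinyl group.
     - Run a Cp2TiCl epoxide-opening/5-exo-dig cyclisation. C9' comes from the epoxide CH2O and the ring closes 2,3-trans.
     - Set C8 and C7 together by hydroboration–oxidation of the (E)-benzylidene oxolane from the face anti to C9'.

2. **Step 3.**
   - Risks: low rate, ee or syn selectivity with the bulky Z bis-boronate.
   - Fallback: use an auxiliary aldol in place of allylboration.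
     - Run a MgCl2/Et3N/TMSCl-catalysed Evans anti-aldol of (R)-4-benzyl-N-[(E)-4-Ar-but-3-enoyl]oxazolidinone with 2.
     - Remove the auxiliary reductively with LiBH4. This gives 9 directly and also removes Step 5.

3. **Step 5.**
   - Risks: stilbene homodimerisation and a sluggish branched olefin.
   - Fallback: form the aryl–vinyl bond instead of the C=C bond, by Heck arylation of 6 with the TIPS ether of 4-iodo-2-methoxyphenol (Pd(OAc)2, Jeffery conditions), which gives the same (E)-styrene 9.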